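**Retrosynthetic overview**

1. The target is the diacetate of a keto diol whose ketone comes from a C5' carbinol. The C4'–C5' bond is cut between a (4'R) secondary pinacol boronic ester and the lithiated α-benzoyloxy carbanion of a C6 fragment (4-methyl-3-methylidenepentyl benzoate). The C3'–C4' bond is cut between a primary boronic ester and (S)-1-lithioethyl benzoate. Both 1,2-metallate shifts are run in one flask.
2. Enabling feature: the ketone carbon C5' is an oxygen-bearing carbon between the CH(CH3) stereocentre C4' and the C6' methylene, and C4' is insulated from the oxepane (ring O1–C2–C3–C4–C5–C6–C7) by the unfunctionalised tether C1'–C3'. C5' can therefore enter as a carbenoid that brings its own oxygen and C4' as a boron-bound carbon, so no enolate is ever formed next to the 7'-methylidene.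
3. The oxepane, the only ring, is closed by 7-endo opening of an (R,R)-trisubstituted epoxide (Shi) by the allylic CH2OH that becomes C7–O1. This sets C2 (inversion) and C3.
4. The acyclic precursor takes its (E)-trisubstituted alkene from zirconium-catalysed methylalumination of 5-chloropent-1-yne and oxirane, and its exocyclic (E)-alkene from Red-Al/I2 on but-2-yne-1,4-diol followed by Negishi coupling. The chloride is the latent boron.
5. Ring order: the oxepane is formed at step 6, before boron is introduced (step 8) and before fragment union (step 11).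

Key step: step 11

Remark: locants follow the oxepane (O1, C2–C7) and the side chain on C2 (C1'–C9', ketone C5'). Ethyl 2,4,6-triisopropylbenzoate, (−)-sparteine and the D-fructose-derived Shi ketone are taken as commercial. The C5' carbinol is carried as a mixture of epimers that converge on the ketone.

**Route**

Step 1
Reactants: 1 5-chloropent-1-yne
Product: 4 (E)-8-chloro-4-methyloct-3-en-1-ol, via alkenyldimethylalane 2 (not isolated), via lithium alkenylalanate 3 (not isolated)
Conditions: Me3Al, Cp2ZrCl2 (0.25 equiv), CH2Cl2, 0 °C to rt; volatiles removed; nBuLi, hexane/THF, −78 °C; oxirane, −78 °C to rt; aq. HCl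
Reagents that add atoms: trimethylaluminium C[Al](C)C; oxirane C1CO1
Why: Zirconium-catalysed Negishi carboalumination adds methyl and aluminium syn across the terminal alkyne with methyl on the internal carbon, and the derived alkenyl alanate should open oxirane with retention of the (E)-geometry.

Step 2
Reactants: 4 (E)-8-chloro-4-methyloct-3-en-1-ol
Product: 5 (E)-8-chloro-1-iodo-4-methyloct-3-ene
Conditions: I2, PPh3, imidazole, CH2Cl2, 0 °C to rt
Reagents that add atoms: iodine II
Why: Appel-type iodination converts the primary alcohol into the iodide by SN2 displacement of the oxyphosphonium group without touching the alkene or the chloride.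

Step 3
Reactants: 6 but-2-yne-1,4-diol
Product: 8 (Z)-2-iodobut-2-ene-1,4-diol, via cyclic alkenylalanate 7 (not isolated)
Conditions: NaAlH2(OCH2CH2OCH3)2 (Red-Al), THF, 0 °C to rt; I2, THF, −78 to 0 °C; aq. Rochelle salt
Reagents that add atoms: iodine II
Why: Hydroxyl-directed trans-hydroalumination of the propargylic diol places aluminium on the distal alkyne carbon in a five-membered alanate, and iodinolysis with retention should give the (Z)-vinyl iodide.

Step 4
Reactants: 5 (E)-8-chloro-1-iodo-4-methyloct-3-ene; 8 (Z)-2-iodobut-2-ene-1,4-diol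
Product: 10 (2E)-2-[(3E)-8-chloro-4-methyloct-3-en-1-yl]but-2-ene-1,4-diol, via alkylzinc iodide 9 (not isolated)
Conditions: 5, Zn dust, LiCl, THF, 40 °C; then slow addition to 8, Pd(OAc)2 (3 mol%), SPhos (6 mol%), THF, rt
Reagents that add atoms: none
Why: LiCl-assisted zinc insertion into the primary iodide (the chloride is inert) and palladium-catalysed Negishi sp3–sp2 coupling with retention of alkene geometry should place the chain cis to the CH2OH on the CH= carbon, slow addition letting the coupling outrun protonation of the alkylzinc by the free hydroxyls.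

Step 5
Reactants: 10 (2E)-2-[(3E)-8-chloro-4-methyloct-3-en-1-yl]but-2-ene-1,4-diol
Product: 11 (2E)-2-{2-[(2R,3R)-3-(3-chloropropyl)-3-methyloxiran-2-yl]ethyl}but-2-ene-1,4-diol
Conditions: D-fructose-derived Shi ketone (0.3 equiv), KHSO5 (Oxone), K2CO3, Bu4NHSO4, MeCN/dimethoxymethane, aq. Na2B4O7/Na2(EDTA) buffer (pH 10.5), 0 °C
Reagents that add atoms: potassium peroxymonosulfate [K+].[O-]S(=O)(=O)OO
Why: Shi asymmetric epoxidation attacks the electron-rich unfunctionalised trisubstituted alkene (the alkene flanked by two CH2OH groups is deactivated) through the spiro transition state and should set both epoxide centres as (R,R) under catalyst control.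

Step 6
Reactants: 11 (2E)-2-{2-[(2R,3R)-3-(3-chloropropyl)-3-methyloxiran-2-yl]ethyl}but-2-ene-1,4-diol
Product: 12 (2S,3R,6E)-2-(3-chloropropyl)-6-(2-hydroxyethylidene)-2-methyloxepan-3-ol
Conditions: camphorsulfonic acid (10 mol%), CH2Cl2, 0 °C
Reagents that add atoms: none
Why: In this acid-catalysed intramolecular epoxide opening the protonated trisubstituted epoxide is attacked at its tertiary carbon by the hydroxymethyl oxygen geminal to the chain (7-endo-tet, inversion, C2 becomes S), the retained C–O bond becomes the (3R)-hydroxyl, and the other hydroxymethyl group could only close a nine-membered ring.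

Step 7
Reactants: 12 (2S,3R,6E)-2-(3-chloropropyl)-6-(2-hydroxyethylidene)-2-methyloxepan-3-ol
Product: 13 (2S,3R,6E)-3-(tert-butyldimethylsilyloxy)-6-[2-(tert-butyldimethylsilyloxy)ethylidene]-2-(3-chloropropyl)-2-methyloxepane
Conditions: TBSOTf (2.5 equiv), 2,6-lutidine, CH2Cl2, −78 to 0 °C
Reagents that add atoms: tert-butyldimethylsilyl trifluoromethanesulfonate CC(C)(C)[Si](C)(C)OS(=O)(=O)C(F)(F)F
Why: Silylation with the triflate and a hindered base protects both the primary allylic and the hindered secondary hydroxyl, so that the later organolithium, base and peroxide steps meet no acidic or acyl group.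

Step 8
Reactants: 13 bis-silyl ether chloride
Product: 14 2-{3-[(2S,3R,6E)-3-(tert-butyldimethylsilyloxy)-6-[2-(tert-butyldimethylsilyloxy)ethylidene]-2-methyloxepan-2-yl]propyl}-4,4,5,5-tetramethyl-1,3,2-dioxaborolane
Conditions: B2pin2, CuI (10 mol%), PPh3 (13 mol%), LiOMe, Bu4NI, DMF, 40 °C
Reagents that add atoms: bis(pinacolato)diboron CC1(C)OB(OC1(C)C)B1OC(C)(C)C(C)(C)O1
Why: Copper-catalysed boryl substitution of a primary alkyl halide (iodide-assisted for the chloride) should convert the latent C3' chloride into the pinacol boronic ester while silyl ethers, the tertiary ether and the trisubstituted alkene stay inert.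

Step 9
Reactants: 15 but-3-yn-1-ol
Product: 17 4-methyl-3-methylidenepentan-1-ol, via alkenylmagnesium chelate 16 (not isolated)
Conditions: iPrMgCl (3 equiv), CuI (20 mol%), THF/Et2O, −20 °C to rt; aq. NH4Cl
Reagents that add atoms: isopropylmagnesium chloride CC(C)[Mg]Cl
Why: Alkoxide-directed copper-catalysed carbomagnesiation of the homopropargylic alcohol delivers the isopropyl group to the internal alkyne carbon through a six-membered magnesium chelate and gives the 1,1-disubstituted alkene on protonation.

Step 10
Reactants: 17 4-methyl-3-methylidenepentan-1-ol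
Product: 18 4-methyl-3-methylidenepentyl 2,4,6-triisopropylbenzoate
Conditions: 2,4,6-triisopropylbenzoyl chloride, Et3N, DMAP (cat.), CH2Cl2, reflux
Reagents that add atoms: 2,4,6-triisopropylbenzoyl chloride CC(C)c1cc(C(C)C)c(C(=O)Cl)c(C(C)C)c1
Why: Acylation of the primary alcohol gives the hindered benzoate, whose carbonyl resists addition and directs lithiation to the O–CH2 group.

Step 11
Reactants: 14 primary pinacol boronic ester; 18 4-methyl-3-methylidenepentyl 2,4,6-triisopropylbenzoate; 19 ethyl 2,4,6-triisopropylbenzoate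
Product: 26 (4R)-1-[(2S,3R,6E)-3-(tert-butyldimethylsilyloxy)-6-[2-(tert-butyldimethylsilyloxy)ethylidene]-2-methyloxepan-2-yl]-4,8-dimethyl-7-methylidenenonan-5-ol (C5' epimers), via lithiated ethyl benzoate 20 (not isolated), via first boron ate complex 21 (not isolated), via secondary boronic ester 22 (not isolated), via lithiated homoallyl benzoate 23 (not isolated), via second boron ate complex 24 (not isolated), via homologated boronic ester 25 (not isolated)
Conditions: 19 (1.3 equiv), (−)-sparteine, sBuLi, Et2O, −78 °C, 5 h; add 14, −78 °C then 35 °C; recool to −78 °C and transfer onto 23 [from 18 (1.6 equiv), TMEDA, sBuLi, Et2O, −78 °C]; −78 °C then 35 °C; THF, 2 M NaOH, 30% H2O2, 0 °C to rt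
Reagents that add atoms: hydrogen peroxide OO
Why: (S)-1-Lithioethyl benzoate 20, formed by (−)-sparteine-directed removal of the pro-S proton, adds to boron of 14 with retention, and the C3' group then shifts from boron to carbon anti to the departing benzoate (inversion at carbon), which fixes C4' as R in 22 and makes the C3'–C4' bond; the second carbenoid 23 adds to 22 and the C4' group migrates with retention of its configuration, which makes the C4'–C5' bond and places boron, then oxygen, on C5'. The closest known reaction type is iterative (assembly-line) lithiation–borylation homologation of primary and secondary pinacol boronic esters with lithiated 2,4,6-triisopropylbenzoates, followed by oxidation. No ring is closed. The only new stereocentre that survives, C4', is under reagent control of the sparteine-derived carbenoid because the ring stereocentres are five bonds away; C5' forms as a mixture and is erased by the next oxidation. Over-homologation should be avoided because tetracoordinate boron accepts no second carbenoid and surplus 20 decomposes on warming before 22 is released; lithiation of 18 at C5' and not at the allylic C6' is secured by the benzoate carbonyl, which directs sBuLi to the adjacent O–CH2 group.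

Step 12
Reactants: 26 C5' carbinol (epimers)
Product: 27 (4R)-1-[(2S,3R,6E)-3-(tert-butyldimethylsilyloxy)-6-[2-(tert-butyldimethylsilyloxy)ethylidene]-2-methyloxepan-2-yl]-4,8-dimethyl-7-methylidenenonan-5-one
Conditions: Dess–Martin periodinane, NaHCO3, CH2Cl2, 0 °C to rt
Reagents that add atoms: none
Why: Dess–Martin oxidation under bicarbonate buffer should convert both carbinol epimers into the ketone without enolising C4' or moving the 7'-methylidene into conjugation.

Step 13
Reactants: 27 bis-silyl ketone
Product: 28 (4R)-1-[(2S,3R,6E)-3-hydroxy-6-(2-hydroxyethylidene)-2-methyloxepan-2-yl]-4,8-dimethyl-7-methylidenenonan-5-one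
Conditions: HF·pyridine, pyridine, THF, 0 °C to rt
Reagents that add atoms: none
Why: Buffered fluoride-mediated desilylation cleaves both silyl ethers under weakly acidic conditions that should spare the epimerisable C4' centre and the β,γ-unsaturated ketone.

Step 14
Reactants: 28 keto diol
Product: 29 (E)-2-[(2S,3R)-3-acetoxy-2-[(4R)-4,8-dimethyl-7-methylidene-5-oxononyl]-2-methyloxepan-6-ylidene]ethyl acetate
Conditions: Ac2O, pyridine, DMAP (cat.), CH2Cl2, 0 °C
Reagents that add atoms: acetic anhydride CC(=O)OC(C)=O
Why: Pyridine/DMAP-catalysed acetylation esterifies the primary allylic and the secondary C3 hydroxyl, the only nucleophiles in the molecule, under conditions mild enough for the α-stereocentre.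

**Compound list**

1 | 5-chloropent-1-yne | C#CCCCCl | starting material
2 | (E)-(5-chloro-2-methylpent-1-en-1-yl)dimethylalane | C[Al](C)/C=C(\C)CCCCl | intermediate
3 | lithium (E)-butyl(5-chloro-2-methylpent-1-en-1-yl)dimethylalanate | [Li+].CCCC[Al-](C)(C)/C=C(\C)CCCCl | intermediate
4 | (E)-8-chloro-4-methyloct-3-en-1-ol | OCC/C=C(\C)CCCCl | intermediate
5 | (E)-8-chloro-1-iodo-4-methyloct-3-ene | ICC/C=C(\C)CCCCl | intermediate
6 | but-2-yne-1,4-diol | OCC#CCO | starting material
7 | disodium cyclic alkenylalanate from trans-hydroalumination of 6 (five-membered oxa-alumina ring, idealised) | [Na+].[Na+].COCCO[Al-]1(OCCOC)OCC=C1C[O-] | intermediate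
8 | (Z)-2-iodobut-2-ene-1,4-diol | OC/C=C(\I)CO | intermediate
9 | (E)-(8-chloro-4-methyloct-3-en-1-yl)zinc iodide (LiCl complex) | I[Zn]CC/C=C(\C)CCCCl | intermediate
10 | (2E)-2-[(3E)-8-chloro-4-methyloct-3-en-1-yl]but-2-ene-1,4-diol | OC/C=C(\CC/C=C(\C)CCCCl)CO | intermediate
11 | (2E)-2-{2-[(2R,3R)-3-(3-chloropropyl)-3-methyloxiran-2-yl]ethyl}but-2-ene-1,4-diol | OC/C=C(\CC[C@H]1O[C@]1(C)CCCCl)CO | intermediate
12 | (2S,3R,6E)-2-(3-chloropropyl)-6-(2-hydroxyethylidene)-2-methyloxepan-3-ol | ClCCC[C@]1(C)OC/C(=C/CO)CC[C@H]1O | intermediate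
13 | (2S,3R,6E)-3-(tert-butyldimethylsilyloxy)-6-[2-(tert-butyldimethylsilyloxy)ethylidene]-2-(3-chloropropyl)-2-methyloxepane | ClCCC[C@]1(C)OC/C(=C/CO[Si](C)(C)C(C)(C)C)CC[C@H]1O[Si](C)(C)C(C)(C)C | intermediate
14 | primary pinacol boronic ester (boron on C3' of the propyl tether of 13) | CC1(C)OB(OC1(C)C)CCC[C@]2(C)OC/C(=C/CO[Si](C)(C)C(C)(C)C)CC[C@H]2O[Si](C)(C)C(C)(C)C | intermediate
15 | but-3-yn-1-ol | C#CCCO | starting material
16 | (Z)-alkenylmagnesium chloride alkoxide chelate from carbomagnesiation of 15 | Cl[Mg]/C=C(\CCO[Mg]Cl)C(C)C | intermediate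
17 | 4-methyl-3-methylidenepentan-1-ol | C=C(CCO)C(C)C | intermediate
18 | 4-methyl-3-methylidenepentyl 2,4,6-triisopropylbenzoate | C=C(CCOC(=O)c1c(C(C)C)cc(C(C)C)cc1C(C)C)C(C)C | intermediate
19 | ethyl 2,4,6-triisopropylbenzoate | CCOC(=O)c1c(C(C)C)cc(C(C)C)cc1C(C)C | starting material
20 | (S)-1-lithioethyl 2,4,6-triisopropylbenzoate ((−)-sparteine complex) | [Li][C@@H](C)OC(=O)c1c(C(C)C)cc(C(C)C)cc1C(C)C | intermediate
21 | lithium boron ate complex of 14 with 20 | [Li+].C[C@@H](OC(=O)c1c(C(C)C)cc(C(C)C)cc1C(C)C)[B-]1(CCC[C@]2(C)OC/C(=C/CO[Si](C)(C)C(C)(C)C)CC[C@H]2O[Si](C)(C)C(C)(C)C)OC(C)(C)C(C)(C)O1 | intermediate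
22 | (R)-secondary pinacol boronic ester (boron and methyl on C4') | C[C@@H](B1OC(C)(C)C(C)(C)O1)CCC[C@]2(C)OC/C(=C/CO[Si](C)(C)C(C)(C)C)CC[C@H]2O[Si](C)(C)C(C)(C)C | intermediate
23 | 1-lithio-4-methyl-3-methylidenepentyl 2,4,6-triisopropylbenzoate (racemic, TMEDA complex) | [Li]C(CC(=C)C(C)C)OC(=O)c1c(C(C)C)cc(C(C)C)cc1C(C)C | intermediate
24 | lithium boron ate complex of 22 with 23 | [Li+].C[C@@H]([B-]1(C(CC(=C)C(C)C)OC(=O)c2c(C(C)C)cc(C(C)C)cc2C(C)C)OC(C)(C)C(C)(C)O1)CCC[C@]3(C)OC/C(=C/CO[Si](C)(C)C(C)(C)C)CC[C@H]3O[Si](C)(C)C(C)(C)C | intermediate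
25 | homologated pinacol boronic ester (boron on C5', (4'R), C5' epimers) | C=C(CC(B1OC(C)(C)C(C)(C)O1)[C@H](C)CCC[C@]2(C)OC/C(=C/CO[Si](C)(C)C(C)(C)C)CC[C@H]2O[Si](C)(C)C(C)(C)C)C(C)C | intermediate
26 | bis-silyl (4R)-nonan-5-ol (C5' epimers) | C=C(CC(O)[C@H](C)CCC[C@]1(C)OC/C(=C/CO[Si](C)(C)C(C)(C)C)CC[C@H]1O[Si](C)(C)C(C)(C)C)C(C)C | intermediate
27 | bis-silyl (4R)-nonan-5-one | C=C(CC(=O)[C@H](C)CCC[C@]1(C)OC/C(=C/CO[Si](C)(C)C(C)(C)C)CC[C@H]1O[Si](C)(C)C(C)(C)C)C(C)C | intermediate
28 | (4R)-1-[(2S,3R,6E)-3-hydroxy-6-(2-hydroxyethylidene)-2-methyloxepan-2-yl]-4,8-dimethyl-7-methylidenenonan-5-one | C=C(CC(=O)[C@H](C)CCC[C@]1(C)OC/C(=C/CO)CC[C@H]1O)C(C)C | intermediate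
29 | (E)-2-[(2S,3R)-3-acetoxy-2-[(4R)-4,8-dimethyl-7-methylidene-5-oxononyl]-2-methyloxepan-6-ylidene]ethyl acetate | C=C(CC(=O)[C@H](C)CCC[C@]1(C)OC/C(=C/COC(C)=O)CC[C@H]1OC(C)=O)C(C)C | target

**Step count**

Total step count: 14. Longest linear sequence: 11 steps (1, 2, 4, 5, 6, 7, 8, 11, 12, 13, 14).

**Steps most likely to fail**

Step 11. The homoallylic benzoate may be deprotonated at the allylic C6' position and lose benzoate. Ate-complex formation between the hindered secondary boronic ester and the carbenoid may be so slow that the carbenoid decomposes first. Salts carried over from the first homologation may slow the second. Fallback: the first homologation is run alone and the secondary boronic ester 22 is isolated. From 22, halide-free vinyllithium gives the lithium vinyl boron ate complex F1. Palladium-catalysed conjunctive cross-coupling (Pd(OAc)2, MandyPhos, THF, 60 °C) with 3-methylbut-1-en-2-yl trifluoromethanesulfonate F2 (from 3-methylbutan-2-one, LDA, PhNTf2) then triggers the same stereoretentive 1,2-shift of C4' from boron to the vinyl α-carbon, while the alkenyl group is delivered to the β-carbon. No carbenoid is needed. The product is boronic ester 25, which is oxidised as in step 11, so the route is rejoined at 26.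

Step 6. The hydroxymethyl oxygen may attack the secondary epoxide carbon (6-exo closure) in competition with the 7-endo opening, or configuration at the tertiary carbon may be lost through a free carbocation. Fallback: the ring is closed at the O1–C7 bond by a 7-exo-tet Williamson reaction. From 10, both allylic hydroxyls are converted into chlorides (MsCl, Et3N; LiCl) to give (2E)-1,4-dichloro-2-[(3E)-8-chloro-4-methyloct-3-en-1-yl]but-2-ene F3. Shi epoxidation as in step 5 gives the (R,R)-epoxide F4. Acid-catalysed hydrolysis (HClO4 cat., THF/H2O, 0 °C) opens it at the tertiary carbon with inversion to the anti diol F5. Silylation of the secondary hydroxyl alone (TBSOTf, 2,6-lutidine, −78 °C) gives the mono-silyl ether F6. KH in THF lets the tertiary alkoxide displace the chloride of the chloromethyl group on the fully substituted alkene carbon, the only one within reach, to give the chloro-oxepane F7. CsOAc in DMF exchanges the remaining allylic chloride for acetate to give F8. Methanolysis (K2CO3, MeOH) gives the allylic alcohol F9, and silylation (TBSCl, imidazole) rejoins the route at 13.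

Step 8. Activation of the unactivated primary C–Cl bond may be sluggish, and the alkyl radical may be reduced to the alkane (protodehalogenation) under the copper–boryl conditions. Fallback: polar instead of radical borylation. From 13, Finkelstein exchange (NaI, acetone, reflux) gives the primary iodide F10. Iodine–lithium exchange (tBuLi, Et2O, −78 °C) and trapping with 2-isopropoxy-4,4,5,5-tetramethyl-1,3,2-dioxaborolane rejoin the route at 14.

**Further compounds**

F1 | step 11 | lithium vinyl boron ate complex of secondary boronic ester 22 | [Li+].C=C[B-]1([C@H](C)CCC[C@]2(C)OC/C(=C/CO[Si](C)(C)C(C)(C)C)CC[C@H]2O[Si](C)(C)C(C)(C)C)OC(C)(C)C(C)(C)O1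
F2 | step 11 | 3-methylbut-1-en-2-yl trifluoromethanesulfonate | C=C(OS(=O)(=O)C(F)(F)F)C(C)C
F3 | step 6 | (2E)-1,4-dichloro-2-[(3E)-8-chloro-4-methyloct-3-en-1-yl]but-2-ene | ClC/C=C(\CC/C=C(\C)CCCCl)CCl
F4 | step 6 | (2E)-1,4-dichloro-2-{2-[(2R,3R)-3-(3-chloropropyl)-3-methyloxiran-2-yl]ethyl}but-2-ene | ClC/C=C(\CC[C@H]1O[C@]1(C)CCCCl)CCl
F5 | step 6 | (2E,6R,7S)-1,10-dichloro-3-(chloromethyl)-7-methyldec-2-ene-6,7-diol | ClC/C=C(\CC[C@@H](O)[C@@](C)(O)CCCCl)CCl
F6 | step 6 | (2E,6R,7S)-6-(tert-butyldimethylsilyloxy)-1,10-dichloro-3-(chloromethyl)-7-methyldec-2-en-7-ol | ClC/C=C(\CC[C@@H](O[Si](C)(C)C(C)(C)C)[C@@](C)(O)CCCCl)CCl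
F7 | step 6 | (2S,3R,6E)-3-(tert-butyldimethylsilyloxy)-6-(2-chloroethylidene)-2-(3-chloropropyl)-2-methyloxepane | ClCCC[C@]1(C)OC/C(=C/CCl)CC[C@H]1O[Si](C)(C)C(C)(C)C
F8 | step 6 | (E)-2-[(2S,3R)-3-(tert-butyldimethylsilyloxy)-2-(3-chloropropyl)-2-methyloxepan-6-ylidene]ethyl acetate | ClCCC[C@]1(C)OC/C(=C/COC(C)=O)CC[C@H]1O[Si](C)(C)C(C)(C)C
F9 | step 6 | (E)-2-[(2S,3R)-3-(tert-butyldimethylsilyloxy)-2-(3-chloropropyl)-2-methyloxepan-6-ylidene]ethanol | ClCCC[C@]1(C)OC/C(=C/CO)CC[C@H]1O[Si](C)(C)C(C)(C)C
F10 | step 8 | (2S,3R,6E)-3-(tert-butyldimethylsilyloxy)-6-[2-(tert-butyldimethylsilyloxy)ethylidene]-2-(3-iodopropyl)-2-methyloxepane | ICCC[C@]1(C)OC/C(=C/CO[Si](C)(C)C(C)(C)C)CC[C@H]1O[Si](C)(C)C(C)(C)C
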